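**Retrosynthetic overview**
1. C1 acid ⇐ primary alcohol (late oxidation); C9 carbinol ⇐ CBS reduction of a C9 α-methylene ketone.
2. C9–C10 bond ⇐ Weinreb amide of the dioxane fragment + 2-lithioalkene made from dihydro-β-ionone (Shapiro).
3. 1,2-Dioxane ⇐ tertiary C6 hydroperoxide closing on a C3 mesylate (SN2, inversion); C6–OOH ⇐ H2O2 opening of a chiral 2,2-disubstituted oxetane (inversion).
4. C3 ⇐ ketoreductase reduction of a β-keto ester; C2 ⇐ Fráter–Seebach methylation; C6 ⇐ Sharpless epoxidation of geraniol, then hydride opening and oxetane closure.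
5. Ring order: oxetane (step 3, sacrificed in step 11), then the 1,2-dioxane (step 12); the cyclohexene ring is bought with dihydro-β-ionone.

Assumption: carbon labels C1–C10 in the text follow the target (C1 = CO2H carbon, C2, C3, C6 and C9 = the four stereocentres); compound names use their own IUPAC locants.

**Step 1**
Reactants: 1 geraniol
Product: 2 [(2R,3R)-3-methyl-3-(4-methylpent-3-en-1-yl)oxiran-2-yl]methanol
Conditions: Ti(OiPr)4 (5 mol %), D-(−)-diethyl tartrate (7.5 mol %), t-BuOOH (1.5 equiv), 4 Å molecular sieves, CH2Cl2, −20 °C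
Reagents that add atoms: tert-butyl hydroperoxide, CC(C)(C)OO
Why: Katsuki–Sharpless asymmetric epoxidation touches only the allylic-alcohol alkene, and the D-(−)-tartrate catalyst gives the (2R,3R)-epoxide (about 95% ee), which fixes the future C6 as the first stereocentre.

**Step 2**
Reactants: 2 epoxy alcohol
Product: 3 (3R)-3,7-dimethyloct-6-ene-1,3-diol
Conditions: NaAlH2(OCH2CH2OMe)2 (Red-Al, 1.5 equiv), THF, 0 °C; H2O/NaOH work-up
Reagents that add atoms: none
Why: Hydroxyl-directed hydride delivery from the alkoxyaluminate opens the 2,3-epoxy alcohol at C2 (SN2), giving the 1,3-diol without touching the tertiary C–O stereocentre.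

**Step 3**
Reactants: 3 diol
Product: 5 (2R)-2-methyl-2-(4-methylpent-3-en-1-yl)oxetane, via primary tosylate 4 (not isolated)
Conditions: n-BuLi (1.0 equiv), THF, 0 °C; TsCl (1.0 equiv), 0 °C; n-BuLi (1.05 equiv), 0 → 60 °C
Reagents that add atoms: 4-methylbenzenesulfonyl chloride, Cc1ccc(cc1)S(Cl)(=O)=O (its atoms stay only in intermediate 4, none in 5)
Why: Selective sulfonylation of the primary alkoxide followed by intramolecular Williamson etherification (4-exo-tet) by the tertiary alkoxide closes the oxetane with retention at the quaternary carbon.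

**Step 4**
Reactants: 5 oxetane
Product: 7 3-[(2R)-2-methyloxetan-2-yl]propanal, via ozonide 6 (not isolated)
Conditions: O3, CH2Cl2, −78 °C; then Me2S, −78 °C → rt
Reagents that add atoms: ozone, [O-][O+]=O
Why: Ozonolysis with reductive work-up cleaves the only alkene, and the oxetane is inert to ozone.

**Step 5**
Reactants: 7 aldehyde
Product: 8 ethyl 5-[(2R)-2-methyloxetan-2-yl]-3-oxopentanoate
Conditions: N2CHCO2Et (1.2 equiv), SnCl2 (10 mol %), CH2Cl2, 0 °C → rt
Reagents that add atoms: ethyl diazoacetate, CCOC(=O)C=[N+]=[N-]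
Why: Roskamp homologation (addition of the diazo ester to the aldehyde, 1,2-hydride shift, loss of N2) gives the β-keto ester under nearly neutral conditions that the oxetane tolerates.

**Step 6**
Reactants: 8 β-keto ester
Product: 9 ethyl (3R)-3-hydroxy-5-[(2R)-2-methyloxetan-2-yl]pentanoate
Conditions: ketoreductase ((R)-selective, NADPH-dependent), NADP+ (cat.), isopropanol (10 vol %), potassium phosphate buffer pH 7.0, 30 °C
Reagents that add atoms: none
Why: A ketoreductase (NADPH-dependent alcohol dehydrogenase class) delivers hydride to one face of the prochiral ketone under catalyst control, setting C3 as (R) without touching ester or oxetane, with isopropanol recycling the cofactor.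

**Step 7**
Reactants: 9 β-hydroxy ester
Product: 11 ethyl (2R,3R)-3-hydroxy-2-methyl-5-[(2R)-2-methyloxetan-2-yl]pentanoate, via dilithium enolate alkoxide 10 (not isolated)
Conditions: LiN(iPr)2 (2.2 equiv), THF, −78 → −30 °C; MeI (1.5 equiv), DMPU, −78 → −10 °C
Reagents that add atoms: iodomethane, CI; lithium diisopropylamide, [Li]N(C(C)C)C(C)C (its lithium stays only in intermediate 10)
Why: Fráter–Seebach alkylation: the chelated dianion is methylated on the face away from the C3 side chain, setting C2 anti to the C3 oxygen (dr ≥ 95:5).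

**Step 8**
Reactants: 11 ester
Product: 12 (2S,3R)-2-methyl-5-[(2R)-2-methyloxetan-2-yl]pentane-1,3-diol
Conditions: LiAlH4, THF, 0 °C
Reagents that add atoms: none
Why: Hydride reduction of the ester to the primary alcohol leaves the stereocentres and, at 0 °C, the oxetane untouched.

**Step 9**
Reactants: 12 diol
Product: 13 (2S,3R)-1-[(tert-butyldiphenylsilyl)oxy]-2-methyl-5-[(2R)-2-methyloxetan-2-yl]pentan-3-ol
Conditions: t-BuPh2SiCl (1.05 equiv), imidazole, CH2Cl2, 0 °C
Reagents that add atoms: tert-butyl(chloro)diphenylsilane, CC(C)(C)[Si](Cl)(c1ccccc1)c1ccccc1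
Why: The bulky silyl chloride silylates only the primary hydroxyl (steric selection), masking C1 as a non-enolisable, base-stable group.

**Step 10**
Reactants: 13 alcohol
Product: 14 (2S,3R)-1-[(tert-butyldiphenylsilyl)oxy]-2-methyl-5-[(2R)-2-methyloxetan-2-yl]pentan-3-yl methanesulfonate
Conditions: MsCl, Et3N, CH2Cl2, −10 °C; used at once
Reagents that add atoms: methanesulfonyl chloride, CS(Cl)(=O)=O
Why: Mesylation of the only free hydroxyl occurs at oxygen with retention and turns C3 into the electrophile for the ring closure.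

**Step 11**
Reactants: 14 mesylate
Product: 15 (2S,3R,6S)-1-[(tert-butyldiphenylsilyl)oxy]-6-hydroperoxy-8-hydroxy-2,6-dimethyloctan-3-yl methanesulfonate
Conditions: H2O2 (anhydrous, in Et2O, 10 equiv), Me3SiOTf (0.2 equiv), Et2O, −78 → 0 °C
Reagents that add atoms: hydrogen peroxide, OO
Why: Lewis acid-promoted perhydrolysis opens the oxetane at its tertiary carbon in an SN2-like step with inversion, which installs the C6–O bond of the target with the required configuration while mesylate and silyl ether survive the cold, briefly acidic medium.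

**Step 12**
Reactants: 15 hydroperoxide
Product: 16 2-[(3S,6S)-6-{(2S)-1-[(tert-butyldiphenylsilyl)oxy]propan-2-yl}-3-methyl-1,2-dioxan-3-yl]ethan-1-ol
Conditions: KOC(CH3)3 (1.05 equiv), 18-crown-6 (1.1 equiv), THF, 0 °C
Reagents that add atoms: none
Why: The peroxide anion (far more acidic than the alcohol, α-effect nucleophile) displaces the mesylate in a 6-exo-tet intramolecular SN2 etherification with inversion at C3, closing the 1,2-dioxane with C3 substituent and C6 methyl cis; the few percent of C6 epimer carried from step 1 is removed here by chromatography.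

**Step 13**
Reactants: 16 alcohol
Product: 17 [(3S,6S)-6-{(2S)-1-[(tert-butyldiphenylsilyl)oxy]propan-2-yl}-3-methyl-1,2-dioxan-3-yl]acetic acid
Conditions: PhI(OAc)2 (2.2 equiv), TEMPO (0.2 equiv), MeCN/H2O 1:1, rt
Reagents that add atoms: water, O
Why: Oxoammonium (TEMPO) oxidation in wet acetonitrile takes the primary alcohol through the aldehyde hydrate to the acid without affecting the O–O bond or the silyl ether.

**Step 14**
Reactants: 17 acid
Product: 19 1-diazo-3-[(3S,6S)-6-{(2S)-1-[(tert-butyldiphenylsilyl)oxy]propan-2-yl}-3-methyl-1,2-dioxan-3-yl]propan-2-one, via mixed carbonic anhydride 18 (not isolated)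
Conditions: isobutyl chloroformate, N-methylmorpholine, THF, −15 °C; then CH2N2 (Et2O), −15 → 0 °C
Reagents that add atoms: diazomethane, C=[N+]=[N-]; isobutyl chloroformate, CC(C)COC(Cl)=O (its atoms stay only in intermediate 18)
Why: First half of the Arndt–Eistert homologation: the activated acid acylates diazomethane to give the α-diazoketone under cold, nearly neutral conditions.

**Step 15**
Reactants: 19 diazoketone
Product: 21 N-methoxy-N-methyl-3-[(3S,6S)-6-{(2S)-1-[(tert-butyldiphenylsilyl)oxy]propan-2-yl}-3-methyl-1,2-dioxan-3-yl]propanamide, via ketene 20 (not isolated)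
Conditions: PhCO2Ag (0.1 equiv), Et3N (1.5 equiv), MeNH(OMe) (2 equiv), THF, −25 → 0 °C, dark
Reagents that add atoms: N,O-dimethylhydroxylamine, CNOC
Why: Wolff rearrangement (loss of N2 with 1,2-shift of the CH2 group, which carries no stereocentre) gives a ketene that the hydroxylamine traps as the one-carbon-longer Weinreb amide, placing the carbonyl at C9.

**Step 16**
Reactants: 22 dihydro-β-ionone
Product: 23 N'-[(2E)-4-(2,6,6-trimethylcyclohex-1-en-1-yl)butan-2-ylidene]-2,4,6-tri(propan-2-yl)benzenesulfonohydrazide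
Conditions: 2,4,6-triisopropylbenzenesulfonohydrazide, MeOH, HCl (cat.), rt
Reagents that add atoms: 2,4,6-tri(propan-2-yl)benzenesulfonohydrazide, NNS(=O)(=O)c1c(C(C)C)cc(C(C)C)cc1C(C)C
Why: Acid-catalysed condensation of the methyl ketone with the sulfonyl hydrazide gives the crystalline (E)-hydrazone needed for the Shapiro reaction.

**Step 17**
Reactants: 23 trisylhydrazone; 21 Weinreb amide
Product: 25 5-[(3S,6S)-6-{(2S)-1-[(tert-butyldiphenylsilyl)oxy]propan-2-yl}-3-methyl-1,2-dioxan-3-yl]-2-[2-(2,6,6-trimethylcyclohex-1-en-1-yl)ethyl]pent-1-en-3-one, via alkenyllithium 24 (not isolated)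
Conditions: 23 (1.5 equiv), n-BuLi (3.0 equiv), THF/TMEDA, −78 → 0 °C (N2 evolution), then −78 °C; 21 (1.0 equiv), −78 °C, 1 h; inverse quench into cold aq. NH4Cl
Reagents that add atoms: n-butyllithium, [Li]CCCC (its lithium stays only in intermediate 24)
Why: The Shapiro reaction gives the less substituted 2-lithioalkene regioselectively, and it adds once to the Weinreb amide (stable chelated tetrahedral adduct) at −78 °C, where an sp2 organolithium attacks the carbonyl far faster than the hindered dialkyl peroxide.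

**Step 18**
Reactants: 25 enone
Product: 26 (3R)-1-[(3R,6S)-6-{(2S)-1-[(tert-butyldiphenylsilyl)oxy]propan-2-yl}-3-methyl-1,2-dioxan-3-yl]-4-methylidene-6-(2,6,6-trimethylcyclohex-1-en-1-yl)hexan-3-ol
Conditions: (S)-2-methyl-CBS-oxazaborolidine (0.2 equiv), catecholborane (1.5 equiv), toluene, −78 °C; then MeOH, aq. work-up
Reagents that add atoms: none
Why: Corey–Bakshi–Shibata reduction: the (S)-oxazaborolidine treats the α-branched vinyl group as the large substituent and delivers hydride to give the (R)-carbinol at C9, while catecholborane at −78 °C neither hydroborates the alkenes nor reduces the peroxide.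

**Step 19**
Reactants: 26 silyl ether
Product: 27 (2S)-2-[(3S,6R)-6-[(3R)-3-hydroxy-4-methylidene-6-(2,6,6-trimethylcyclohex-1-en-1-yl)hexyl]-6-methyl-1,2-dioxan-3-yl]propan-1-ol
Conditions: HF·pyridine, pyridine, THF, 0 °C → rt
Reagents that add atoms: none
Why: Buffered fluoride desilylation frees the C1 alcohol under non-basic conditions that cannot trigger base-induced peroxide fragmentation.

**Step 20**
Reactants: 27 diol
Product: 28 (2R)-2-[(3S,6R)-6-[(3R)-3-hydroxy-4-methylidene-6-(2,6,6-trimethylcyclohex-1-en-1-yl)hexyl]-6-methyl-1,2-dioxan-3-yl]propanal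
Conditions: PhI(OAc)2 (1.1 equiv), TEMPO (0.1 equiv), CH2Cl2, 0 °C → rt
Reagents that add atoms: none
Why: The sterically demanding oxoammonium oxidant (TEMPO oxidation) oxidises the primary alcohol much faster than the hindered secondary allylic one and is mild enough not to epimerise C2.

**Step 21**
Reactants: 28 aldehyde
Product: 29 (2R)-2-[(3S,6R)-6-[(3R)-3-hydroxy-4-methylidene-6-(2,6,6-trimethylcyclohex-1-en-1-yl)hexyl]-6-methyl-1,2-dioxan-3-yl]propanoic acid
Conditions: NaClO2, NaH2PO4, 2-methylbut-2-ene (excess), t-BuOH/H2O, 0 °C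
Reagents that add atoms: sodium chlorite, [Na+].[O-]Cl=O
Why: Pinnick oxidation at buffered pH converts the aldehyde to the acid, and the alkene scavenger removes HOCl so that the alkenes, the allylic alcohol and the peroxide survive.

**Compound list**
1 | geraniol, (2E)-3,7-dimethylocta-2,6-dien-1-ol | CC(C)=CCC/C(C)=C/CO | starting material
2 | [(2R,3R)-3-methyl-3-(4-methylpent-3-en-1-yl)oxiran-2-yl]methanol | OC[C@H]1O[C@]1(C)CCC=C(C)C | intermediate
3 | (3R)-3,7-dimethyloct-6-ene-1,3-diol | OCC[C@@](O)(C)CCC=C(C)C | intermediate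
4 | (3R)-3-hydroxy-3,7-dimethyloct-6-en-1-yl 4-methylbenzenesulfonate (lithium alkoxide in the flask) | Cc1ccc(cc1)S(=O)(=O)OCC[C@@](O)(C)CCC=C(C)C | intermediate
5 | (2R)-2-methyl-2-(4-methylpent-3-en-1-yl)oxetane | C1CO[C@]1(C)CCC=C(C)C | intermediate
6 | 3,3-dimethyl-5-{2-[(2R)-2-methyloxetan-2-yl]ethyl}-1,2,4-trioxolane (both C5 epimers) | C1CO[C@]1(C)CCC1OOC(C)(C)O1 | intermediate
7 | 3-[(2R)-2-methyloxetan-2-yl]propanal | C1CO[C@]1(C)CCC=O | intermediate
8 | ethyl 5-[(2R)-2-methyloxetan-2-yl]-3-oxopentanoate | C1CO[C@]1(C)CCC(=O)CC(=O)OCC | intermediate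
9 | ethyl (3R)-3-hydroxy-5-[(2R)-2-methyloxetan-2-yl]pentanoate | C1CO[C@]1(C)CC[C@@H](O)CC(=O)OCC | intermediate
10 | dilithium salt of 9 (C3 alkoxide and chelated ester enolate) | CCO/C(O[Li])=C/[C@H](O[Li])CC[C@]1(C)CCO1 | intermediate
11 | ethyl (2R,3R)-3-hydroxy-2-methyl-5-[(2R)-2-methyloxetan-2-yl]pentanoate | C1CO[C@]1(C)CC[C@@H](O)[C@@H](C)C(=O)OCC | intermediate
12 | (2S,3R)-2-methyl-5-[(2R)-2-methyloxetan-2-yl]pentane-1,3-diol | C1CO[C@]1(C)CC[C@@H](O)[C@@H](C)CO | intermediate
13 | (2S,3R)-1-[(tert-butyldiphenylsilyl)oxy]-2-methyl-5-[(2R)-2-methyloxetan-2-yl]pentan-3-ol | C1CO[C@]1(C)CC[C@@H](O)[C@@H](C)CO[Si](c1ccccc1)(c1ccccc1)C(C)(C)C | intermediate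
14 | (2S,3R)-1-[(tert-butyldiphenylsilyl)oxy]-2-methyl-5-[(2R)-2-methyloxetan-2-yl]pentan-3-yl methanesulfonate | C1CO[C@]1(C)CC[C@@H](OS(C)(=O)=O)[C@@H](C)CO[Si](c1ccccc1)(c1ccccc1)C(C)(C)C | intermediate
15 | (2S,3R,6S)-1-[(tert-butyldiphenylsilyl)oxy]-6-hydroperoxy-8-hydroxy-2,6-dimethyloctan-3-yl methanesulfonate | OCC[C@](OO)(C)CC[C@@H](OS(C)(=O)=O)[C@@H](C)CO[Si](c1ccccc1)(c1ccccc1)C(C)(C)C | intermediate
16 | 2-[(3S,6S)-6-{(2S)-1-[(tert-butyldiphenylsilyl)oxy]propan-2-yl}-3-methyl-1,2-dioxan-3-yl]ethan-1-ol | OCC[C@]1(C)CC[C@@H]([C@@H](C)CO[Si](c2ccccc2)(c2ccccc2)C(C)(C)C)OO1 | intermediate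
17 | [(3S,6S)-6-{(2S)-1-[(tert-butyldiphenylsilyl)oxy]propan-2-yl}-3-methyl-1,2-dioxan-3-yl]acetic acid | OC(=O)C[C@]1(C)CC[C@@H]([C@@H](C)CO[Si](c2ccccc2)(c2ccccc2)C(C)(C)C)OO1 | intermediate
18 | mixed anhydride of acid 17 with isobutyl hydrogen carbonate | CC(C)COC(=O)OC(=O)C[C@]1(C)CC[C@@H]([C@@H](C)CO[Si](c2ccccc2)(c2ccccc2)C(C)(C)C)OO1 | intermediate
19 | 1-diazo-3-[(3S,6S)-6-{(2S)-1-[(tert-butyldiphenylsilyl)oxy]propan-2-yl}-3-methyl-1,2-dioxan-3-yl]propan-2-one | [N-]=[N+]=CC(=O)C[C@]1(C)CC[C@@H]([C@@H](C)CO[Si](c2ccccc2)(c2ccccc2)C(C)(C)C)OO1 | intermediate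
20 | 3-[(3S,6S)-6-{(2S)-1-[(tert-butyldiphenylsilyl)oxy]propan-2-yl}-3-methyl-1,2-dioxan-3-yl]prop-1-en-1-one (ketene) | O=C=CC[C@]1(C)CC[C@@H]([C@@H](C)CO[Si](c2ccccc2)(c2ccccc2)C(C)(C)C)OO1 | intermediate
21 | N-methoxy-N-methyl-3-[(3S,6S)-6-{(2S)-1-[(tert-butyldiphenylsilyl)oxy]propan-2-yl}-3-methyl-1,2-dioxan-3-yl]propanamide | CON(C)C(=O)CC[C@]1(C)CC[C@@H]([C@@H](C)CO[Si](c2ccccc2)(c2ccccc2)C(C)(C)C)OO1 | intermediate
22 | dihydro-β-ionone, 4-(2,6,6-trimethylcyclohex-1-en-1-yl)butan-2-one | CC(=O)CCC1=C(C)CCCC1(C)C | starting material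
23 | N'-[(2E)-4-(2,6,6-trimethylcyclohex-1-en-1-yl)butan-2-ylidene]-2,4,6-tri(propan-2-yl)benzenesulfonohydrazide | C/C(=N\NS(=O)(=O)c1c(C(C)C)cc(C(C)C)cc1C(C)C)CCC1=C(C)CCCC1(C)C | intermediate
24 | [4-(2,6,6-trimethylcyclohex-1-en-1-yl)but-1-en-2-yl]lithium | [Li]C(=C)CCC1=C(C)CCCC1(C)C | intermediate
25 | 5-[(3S,6S)-6-{(2S)-1-[(tert-butyldiphenylsilyl)oxy]propan-2-yl}-3-methyl-1,2-dioxan-3-yl]-2-[2-(2,6,6-trimethylcyclohex-1-en-1-yl)ethyl]pent-1-en-3-one | C=C(CCC1=C(C)CCCC1(C)C)C(=O)CC[C@]1(C)CC[C@@H]([C@@H](C)CO[Si](c2ccccc2)(c2ccccc2)C(C)(C)C)OO1 | intermediate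
26 | (3R)-1-[(3R,6S)-6-{(2S)-1-[(tert-butyldiphenylsilyl)oxy]propan-2-yl}-3-methyl-1,2-dioxan-3-yl]-4-methylidene-6-(2,6,6-trimethylcyclohex-1-en-1-yl)hexan-3-ol | C=C(CCC1=C(C)CCCC1(C)C)[C@H](O)CC[C@]1(C)CC[C@@H]([C@@H](C)CO[Si](c2ccccc2)(c2ccccc2)C(C)(C)C)OO1 | intermediate
27 | (2S)-2-[(3S,6R)-6-[(3R)-3-hydroxy-4-methylidene-6-(2,6,6-trimethylcyclohex-1-en-1-yl)hexyl]-6-methyl-1,2-dioxan-3-yl]propan-1-ol | C=C(CCC1=C(C)CCCC1(C)C)[C@H](O)CC[C@]1(C)CC[C@@H]([C@@H](C)CO)OO1 | intermediate
28 | (2R)-2-[(3S,6R)-6-[(3R)-3-hydroxy-4-methylidene-6-(2,6,6-trimethylcyclohex-1-en-1-yl)hexyl]-6-methyl-1,2-dioxan-3-yl]propanal | C=C(CCC1=C(C)CCCC1(C)C)[C@H](O)CC[C@]1(C)CC[C@@H]([C@@H](C)C=O)OO1 | intermediate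
29 | (2R)-2-[(3S,6R)-6-[(3R)-3-hydroxy-4-methylidene-6-(2,6,6-trimethylcyclohex-1-en-1-yl)hexyl]-6-methyl-1,2-dioxan-3-yl]propanoic acid (CNP0205216.4) | C=C(CCC1=C(C)CCCC1(C)C)[C@H](O)CC[C@]1(C)CC[C@@H]([C@@H](C)C(=O)O)OO1 | target

**Totals**
Total step count: 21 (20 in the main line plus step 16 for hydrazone 23).
Longest linear sequence: 20 steps (steps 1–15 and 17–21, from geraniol).

**Three steps most likely to fail, with fallbacks**

Step 11 (oxetane perhydrolysis). The Lewis acid could cause elimination, or partial ionisation could erode the C6 configuration. The fallback reverses the order of the two C–O bond formations and sets out from 14. The mesylate is displaced first by hydroperoxide anion (50% H2O2, CsOH·H2O, DMF, 0 °C; SN2 with inversion at C3). This gives tert-butyl{[(2S,3S)-3-hydroperoxy-2-methyl-5-[(2R)-2-methyloxetan-2-yl]pentyl]oxy}diphenylsilane F1. The secondary hydroperoxide then opens the oxetane intramolecularly (Yb(OTf)3 or Me3SiOTf cat., CH2Cl2, −78 → 0 °C; 6-exo attack at the tertiary carbon with inversion at C6). Both centres are inverted exactly as in the main line, so the product is 16 and the route is rejoined there.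

Step 17 (alkenyllithium addition beside the peroxide). If the organolithium attacks the O–O bond, the polar addition is replaced by a palladium-catalysed acyl cross-coupling (Fukuyama coupling). The fallback sets out from 19 (with 23 as before). The Wolff rearrangement of 19 is run photochemically in the presence of ethanethiol (365 nm, EtSH, THF, 0 °C) to give S-ethyl 3-[(3S,6S)-6-{(2S)-1-[(tert-butyldiphenylsilyl)oxy]propan-2-yl}-3-methyl-1,2-dioxan-3-yl]propanethioate F2. The Shapiro alkenyllithium 24 is transmetalated with ZnI2 (THF, −78 → 0 °C) to [4-(2,6,6-trimethylcyclohex-1-en-1-yl)but-1-en-2-yl]zinc iodide F3. F2 and F3 are coupled with PdCl2(PPh3)2 (5 mol %) in THF/toluene at rt to give enone 25, where the route is rejoined.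

Step 20 (primary versus secondary allylic alcohol oxidation). If the C9 allylic alcohol is also oxidised, the acid is established before the carbinol exists. The fallback sets out from 25. Desilylation (HF·pyridine, pyridine, THF) gives 5-[(3S,6S)-6-[(2S)-1-hydroxypropan-2-yl]-3-methyl-1,2-dioxan-3-yl]-2-[2-(2,6,6-trimethylcyclohex-1-en-1-yl)ethyl]pent-1-en-3-one F4. Oxidation with PhI(OAc)2/TEMPO in MeCN/H2O gives (2R)-2-[(3S,6S)-6-methyl-6-[4-methylidene-3-oxo-6-(2,6,6-trimethylcyclohex-1-en-1-yl)hexyl]-1,2-dioxan-3-yl]propanoic acid F5. An (R)-selective ketoreductase (NADPH, isopropanol, pH 7 buffer, DMSO co-solvent, 30 °C) then reduces the enone carbonyl in the presence of the free acid and the peroxide. This gives the target 29 directly, where the route is rejoined.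

**Further compounds**
F1 | step 11 | tert-butyl{[(2S,3S)-3-hydroperoxy-2-methyl-5-[(2R)-2-methyloxetan-2-yl]pentyl]oxy}diphenylsilane | C1CO[C@]1(C)CC[C@H](OO)[C@@H](C)CO[Si](c1ccccc1)(c1ccccc1)C(C)(C)C
F2 | step 17 | S-ethyl 3-[(3S,6S)-6-{(2S)-1-[(tert-butyldiphenylsilyl)oxy]propan-2-yl}-3-methyl-1,2-dioxan-3-yl]propanethioate | CCSC(=O)CC[C@]1(C)CC[C@@H]([C@@H](C)CO[Si](c2ccccc2)(c2ccccc2)C(C)(C)C)OO1
F3 | step 17 | [4-(2,6,6-trimethylcyclohex-1-en-1-yl)but-1-en-2-yl]zinc iodide | C=C([Zn]I)CCC1=C(C)CCCC1(C)C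
F4 | step 20 | 5-[(3S,6S)-6-[(2S)-1-hydroxypropan-2-yl]-3-methyl-1,2-dioxan-3-yl]-2-[2-(2,6,6-trimethylcyclohex-1-en-1-yl)ethyl]pent-1-en-3-one | C=C(CCC1=C(C)CCCC1(C)C)C(=O)CC[C@]1(C)CC[C@@H]([C@@H](C)CO)OO1
F5 | step 20 | (2R)-2-[(3S,6S)-6-methyl-6-[4-methylidene-3-oxo-6-(2,6,6-trimethylcyclohex-1-en-1-yl)hexyl]-1,2-dioxan-3-yl]propanoic acid | C=C(CCC1=C(C)CCCC1(C)C)C(=O)CC[C@]1(C)CC[C@@H]([C@@H](C)C(=O)O)OO1
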